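**Retrosynthetic overview**

1. Hippolide H (33) comes from one-step removal of two silyl ethers and one acetal from butenolide 32. The butenolide is the only ring of the target and is formed last, from α-hydroxy ketone 30 and Ph3P=C=C=O (O-acylation, then intramolecular Wittig).
2. Ketone 30 comes from dioxolanone 25 and an alkoxymethyllithium. The C5–C6 bond of 25 is made by a photochemical iron/nickel decarboxylative alkenylation of acid 24 (from D-malic acid, carries C4) with (Z)-alkenyl iodide 22.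
3. Iodide 22 (C6=C7 geometry, C7–C8 bond) comes from alkoxide-directed anti-carbomagnesiation of propargyl alcohol by the Grignard reagent of bromide 16, then iodination.
4. Bromide 16 comes from enyne 12 by Zr-catalysed carboalumination and oxirane opening (C10=C11, C9–C10). Enyne 12 is made by nickel-electrocatalytic decarboxylative alkenylation (C13–C14) of pent-4-ynoic acid with (E)-alkenyl iodide 9.
5. Iodide 9 comes from enynol 6, made from (R)-5-oxotetrahydrofuran-2-carboxylic acid 1 (carries C18). Ring order: the lactone of 1 is opened in step 3, the dioxolanone is made in step 11 and opened in step 14, and the butenolide is closed in step 15.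

Assumption and labels: 1 and D-malic acid (23) are taken as the purchased carriers of the two stereocentres. Carbons are labelled C1 (lactone C=O), C2, C3 (bears CH2OH), C4 (ring CH–O), then C5 to C20 (=CH2) along the chain. TBS = tert-butyldimethylsilyl, TBSO = TBS-oxy.

**Route**

Step 1
Reactants: 1 (R)-5-oxotetrahydrofuran-2-carboxylic acid
Product: 3 (R)-5-acetyldihydrofuran-2(3H)-one, via acid chloride 2 (not isolated)
Conditions: (COCl)2, DMF (cat.), CH2Cl2, 0→23 °C; evaporate; Me2Zn, Pd(PPh3)4 (3 mol%), THF, 0 °C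
Reagents that add atoms: dimethylzinc C[Zn]C
Why: Acid chloride formation and palladium-catalysed Negishi acylation give the methyl ketone without base, so the lactone is untouched and the C18 stereocentre bought in 1 is not enolised.

Step 2
Reactants: 3 (R)-5-acetyldihydrofuran-2(3H)-one
Product: 4 (R)-5-(prop-1-en-2-yl)dihydrofuran-2(3H)-one
Conditions: Zn, CH2Br2, TiCl4, THF–CH2Cl2, 0→23 °C
Reagents that add atoms: dibromomethane BrCBr
Why: Takai–Lombardo methylenation is non-basic and selective for the ketone over the lactone, so the isopropenyl group is installed without epimerising the adjacent C18 centre.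

Step 3
Reactants: 4 (R)-5-(prop-1-en-2-yl)dihydrofuran-2(3H)-one
Product: 6 (R)-2-methylhept-1-en-6-yn-3-ol, via lactol 5 (not isolated)
Conditions: i-Bu2AlH (1.1 equiv), CH2Cl2, −78 °C; then MeOH, K2CO3, dimethyl (1-diazo-2-oxopropyl)phosphonate, −78→23 °C
Reagents that add atoms: dimethyl (1-diazo-2-oxopropyl)phosphonate COP(=O)(OC)C(=[N+]=[N-])C(C)=O
Why: Partial reduction to the lactol and one-pot Ohira–Bestmann homologation of its open hydroxy-aldehyde form give the terminal alkyne (C14≡C15); the carbinol centre is remote from the reacting carbon and is retained.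

Step 4
Reactants: 6 (R)-2-methylhept-1-en-6-yn-3-ol
Product: 7 (R)-tert-butyldimethyl[(2-methylhept-1-en-6-yn-3-yl)oxy]silane
Conditions: TBSCl, imidazole, DMF, 23 °C
Reagents that add atoms: tert-butyldimethylsilyl chloride CC(C)(C)[Si](C)(C)Cl
Why: Standard silylation protects the C18 hydroxyl for the organometallic and halogenation steps that follow.

Step 5
Reactants: 7 (R)-tert-butyldimethyl[(2-methylhept-1-en-6-yn-3-yl)oxy]silane
Product: 9 (R,E)-tert-butyl[(7-iodo-2,6-dimethylhepta-1,6-dien-3-yl)oxy]dimethylsilane, via alkenyldimethylalane 8 (not isolated)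
Conditions: AlMe3 (2.5 equiv), (C5H5)2ZrCl2 (25 mol%), CH2Cl2, 0→23 °C; then I2, THF, −30→0 °C
Reagents that add atoms: trimethylaluminium C[Al](C)C; iodine II
Why: Negishi Zr-catalysed syn-methylalumination of the terminal alkyne, then iodinolysis with retention, fixes the (E)-C14=C15 trisubstituted alkene; the 1,1-disubstituted alkene does not react.

Step 6
Reactants: 9 (R,E)-tert-butyl[(7-iodo-2,6-dimethylhepta-1,6-dien-3-yl)oxy]dimethylsilane; 10 pent-4-ynoic acid
Product: 12 (R,E)-tert-butyl[(2,6-dimethylundeca-1,6-dien-10-yn-3-yl)oxy]dimethylsilane, via N-hydroxyphthalimide ester 11 (not isolated)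
Conditions: 10, N-hydroxyphthalimide, N,N′-diisopropylcarbodiimide, DMAP (cat.), THF, 23 °C; then 9, NiCl2·6H2O (10 mol%), 2,2′-bipyridine (10 mol%), AgNO3 (0.3 equiv), DMF, Mg anode, reticulated vitreous carbon cathode, constant current, 23 °C
Reagents that add atoms: none
Why: Nickel-electrocatalytic decarboxylative alkenylation (cathodic reduction of the redox-active ester to a primary radical, capture by the alkenylnickel from 9, reductive elimination) forms C13–C14 with retention of the (E)-geometry.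

Step 7
Reactants: 12 (R,E)-tert-butyl[(2,6-dimethylundeca-1,6-dien-10-yn-3-yl)oxy]dimethylsilane
Product: 15 (3E,7E,11R)-11-(TBSO)-4,8,12-trimethyltrideca-3,7,12-trien-1-ol, via alkenyldimethylalane 13 (not isolated), via lithium alkenylaluminate 14 (not isolated)
Conditions: AlMe3, (C5H5)2ZrCl2 (25 mol%), CH2Cl2, 23 °C; evaporate; n-BuLi, hexane–THF, −78→0 °C; oxirane, 0→23 °C; aq. NH4Cl
Reagents that add atoms: trimethylaluminium C[Al](C)C; oxirane C1CO1
Why: A second Negishi carboalumination sets (E)-C10=C11, and the aluminate opens oxirane with retention at the alkenyl carbon to add C9 and C8 as a primary alcohol.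

Step 8
Reactants: 15 (3E,7E,11R)-11-(TBSO)-4,8,12-trimethyltrideca-3,7,12-trien-1-ol
Product: 16 {[(3R,6E,10E)-13-bromo-2,6,10-trimethyltrideca-1,6,10-trien-3-yl]oxy}(tert-butyl)dimethylsilane
Conditions: CBr4, PPh3, 2,6-lutidine, CH2Cl2, 0 °C
Reagents that add atoms: carbon tetrabromide BrC(Br)(Br)Br
Why: The Appel reaction converts the primary homoallylic alcohol to the bromide under buffered conditions that leave the silyl ether and the alkenes intact.

Step 9
Reactants: 16 {[(3R,6E,10E)-13-bromo-2,6,10-trimethyltrideca-1,6,10-trien-3-yl]oxy}(tert-butyl)dimethylsilane; 17 prop-2-yn-1-ol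
Product: 21 (2Z,5E,9E,13R)-13-(TBSO)-2-(iodomethylidene)-6,10,14-trimethylpentadeca-5,9,14-trien-1-ol, via Grignard reagent 18 (not isolated), via chloromagnesium propynolate 19 (not isolated), via alkenylmagnesium alkoxide 20 (not isolated)
Conditions: 16, Mg, THF, 40 °C; add to 17 (1.5 equiv) pre-treated with i-PrMgCl (THF, −20 °C), CuI (10 mol%), 0→23 °C; then I2, THF, −78→0 °C
Reagents that add atoms: iodine II
Why: Copper-catalysed, alkoxide-directed anti-carbomagnesiation of the propargylic alkoxide puts the alkyl group on the internal carbon (C7–C8) and magnesium cis to CH2O, so iodinolysis gives the (Z)-iodide with iodine cis to CH2OH, the geometry needed at C6=C7.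

Step 10
Reactants: 21 (2Z,5E,9E,13R)-13-(TBSO)-2-(iodomethylidene)-6,10,14-trimethylpentadeca-5,9,14-trien-1-ol
Product: 22 tert-butyl{[(2Z,5E,9E,13R)-13-(TBSO)-2-(iodomethylidene)-6,10,14-trimethylpentadeca-5,9,14-trien-1-yl]oxy}dimethylsilane
Conditions: TBSCl, imidazole, DMF, 23 °C
Reagents that add atoms: tert-butyldimethylsilyl chloride CC(C)(C)[Si](C)(C)Cl
Why: Silylation masks the allylic hydroxyl so that it cannot bind iron in step 12 or react with the ketenylidene ylide in step 15.

Step 11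
Reactants: 23 D-malic acid, (R)-2-hydroxybutanedioic acid
Product: 24 (R)-2-(2,2-dimethyl-5-oxo-1,3-dioxolan-4-yl)acetic acid
Conditions: 2,2-dimethoxypropane, TsOH·H2O (cat.), 23 °C
Reagents that add atoms: 2,2-dimethoxypropane COC(C)(C)OC
Why: Acetonide formation ties up the α-hydroxy acid as the five-membered dioxolanone and leaves the β-carboxyl free; the purchased stereocentre (future C4) is not touched.

Step 12
Reactants: 22 tert-butyl{[(2Z,5E,9E,13R)-13-(TBSO)-2-(iodomethylidene)-6,10,14-trimethylpentadeca-5,9,14-trien-1-yl]oxy}dimethylsilane; 24 (R)-2-(2,2-dimethyl-5-oxo-1,3-dioxolan-4-yl)acetic acid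
Product: 25 (R)-5-[(2Z,6E,10E,14R)-14-(TBSO)-3-(TBSO-methyl)-7,11,15-trimethylhexadeca-2,6,10,15-tetraen-1-yl]-2,2-dimethyl-1,3-dioxolan-4-one
Conditions: 24 (2 equiv), Fe(OTf)3 (10 mol%), NiBr2(dme) (10 mol%), 4,4′-di-tert-butyl-2,2′-bipyridine (12 mol%), Cs2CO3, DMA, 390 nm LEDs, 25 °C
Reagents that add atoms: none
Why: Proposed new method: the caesium carboxylate of 24 binds trivalent iron, and 390 nm ligand-to-metal charge transfer gives divalent iron and a carboxyl radical that loses CO2 to the primary C5 radical, while monovalent nickel adds oxidatively to the C–I bond of 22 with retention, divalent iron reduces the resulting trivalent nickel to an alkenyl divalent nickel species, and this captures the radical and reductively eliminates the C5–C6 bond, so the C4 stereocentre (one carbon from the radical) and the alkene geometry are untouched; closest known reaction type: iron/nickel dual photocatalytic decarboxylative arylation of free aliphatic acids with aryl iodides, and the nickel-electrocatalytic decarboxylative alkenylation of step 6.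

Step 13
Reactants: 26 (tributylstannyl)methanol
Product: 27 tributyl[(1-ethoxyethoxy)methyl]stannane
Conditions: ethyl vinyl ether, pyridinium p-toluenesulfonate (cat.), CH2Cl2, 23 °C
Reagents that add atoms: ethyl vinyl ether C=COCC
Why: Acid-catalysed acetalisation gives the protected hydroxymethyl-anion precursor; the acetal is removed later by the same mild acid that removes the silyl groups.

Step 14
Reactants: 25 (R)-5-[(2Z,6E,10E,14R)-14-(TBSO)-3-(TBSO-methyl)-7,11,15-trimethylhexadeca-2,6,10,15-tetraen-1-yl]-2,2-dimethyl-1,3-dioxolan-4-one; 27 tributyl[(1-ethoxyethoxy)methyl]stannane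
Product: 30 (3R,5Z,9E,13E,17R)-17-(TBSO)-6-(TBSO-methyl)-1-(1-ethoxyethoxy)-3-hydroxy-10,14,18-trimethylnonadeca-5,9,13,18-tetraen-2-one, via alkoxymethyllithium 28 (not isolated), via lithium hemiketal alkoxide 29 (not isolated)
Conditions: 27 (2.2 equiv), n-BuLi, THF, −78 °C; then 25, −78 °C; aq. NH4Cl, −78→23 °C
Reagents that add atoms: none
Why: Tin–lithium exchange gives the α-alkoxymethyllithium, which adds once to the activated dioxolanone carbonyl; the lithium hemiketal is stable at −78 °C and on work-up loses acetone to give the α-hydroxy ketone with the C4 centre retained.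

Step 15
Reactants: 30 (3R,5Z,9E,13E,17R)-17-(TBSO)-6-(TBSO-methyl)-1-(1-ethoxyethoxy)-3-hydroxy-10,14,18-trimethylnonadeca-5,9,13,18-tetraen-2-one
Product: 32 (R)-4-[(1-ethoxyethoxy)methyl]-5-[(2Z,6E,10E,14R)-14-(TBSO)-3-(TBSO-methyl)-7,11,15-trimethylhexadeca-2,6,10,15-tetraen-1-yl]furan-2(5H)-one, via phosphoranylidene ester 31 (not isolated)
Conditions: Ph3P=C=C=O (1.2 equiv), toluene, 80 °C
Reagents that add atoms: (triphenylphosphoranylidene)ketene O=C=C=P(c1ccccc1)(c1ccccc1)c1ccccc1
Why: The only free hydroxyl adds to the ketenylidene ylide (Bestmann ylide) and the resulting ester ylide closes onto the ketone by intramolecular Wittig reaction, forming the butenolide ring under neutral conditions that do not epimerise C4.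

Step 16
Reactants: 32 (R)-4-[(1-ethoxyethoxy)methyl]-5-[(2Z,6E,10E,14R)-14-(TBSO)-3-(TBSO-methyl)-7,11,15-trimethylhexadeca-2,6,10,15-tetraen-1-yl]furan-2(5H)-one
Product: 33 hippolide H, (R)-5-[(2Z,6E,10E,14R)-14-hydroxy-3-(hydroxymethyl)-7,11,15-trimethylhexadeca-2,6,10,15-tetraen-1-yl]-4-(hydroxymethyl)furan-2(5H)-one
Conditions: HF (48% aq.), MeCN, 0→23 °C
Reagents that add atoms: none
Why: Mildly acidic aqueous fluoride cleaves both silyl ethers and the ethoxyethyl acetal in one operation; no base is used, so the butenolide C4–H is not epimerised.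

**Compound list**

1 | (R)-5-oxotetrahydrofuran-2-carboxylic acid | OC(=O)[C@H]1CCC(=O)O1 | starting material
2 | (R)-5-oxotetrahydrofuran-2-carbonyl chloride | ClC(=O)[C@H]1CCC(=O)O1 | intermediate
3 | (R)-5-acetyldihydrofuran-2(3H)-one | CC(=O)[C@H]1CCC(=O)O1 | intermediate
4 | (R)-5-(prop-1-en-2-yl)dihydrofuran-2(3H)-one | C=C(C)[C@H]1CCC(=O)O1 | intermediate
5 | (5R)-5-(prop-1-en-2-yl)tetrahydrofuran-2-ol (lactol, both anomers) | C=C(C)[C@H]1CCC(O)O1 | intermediate
6 | (R)-2-methylhept-1-en-6-yn-3-ol | C=C(C)[C@H](O)CCC#C | intermediate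
7 | (R)-tert-butyldimethyl[(2-methylhept-1-en-6-yn-3-yl)oxy]silane | C=C(C)[C@H](O[Si](C)(C)C(C)(C)C)CCC#C | intermediate
8 | [(1E,5R)-5-(TBSO)-2,6-dimethylhepta-1,6-dien-1-yl]dimethylalane | C=C(C)[C@H](O[Si](C)(C)C(C)(C)C)CC/C(C)=C/[Al](C)C | intermediate
9 | (R,E)-tert-butyl[(7-iodo-2,6-dimethylhepta-1,6-dien-3-yl)oxy]dimethylsilane | C=C(C)[C@H](O[Si](C)(C)C(C)(C)C)CC/C(C)=C/I | intermediate
10 | pent-4-ynoic acid | C#CCCC(=O)O | starting material
11 | 1,3-dioxoisoindolin-2-yl pent-4-ynoate | C#CCCC(=O)ON1C(=O)c2ccccc2C1=O | intermediate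
12 | (R,E)-tert-butyl[(2,6-dimethylundeca-1,6-dien-10-yn-3-yl)oxy]dimethylsilane | C=C(C)[C@H](O[Si](C)(C)C(C)(C)C)CC/C(C)=C/CCC#C | intermediate
13 | [(1E,5E,9R)-9-(TBSO)-2,6,10-trimethylundeca-1,5,10-trien-1-yl]dimethylalane | C=C(C)[C@H](O[Si](C)(C)C(C)(C)C)CC/C(C)=C/CC/C(C)=C/[Al](C)C | intermediate
14 | lithium butyl[(1E,5E,9R)-9-(TBSO)-2,6,10-trimethylundeca-1,5,10-trien-1-yl]dimethylaluminate | [Li+].C=C(C)[C@H](O[Si](C)(C)C(C)(C)C)CC/C(C)=C/CC/C(C)=C/[Al-](C)(C)CCCC | intermediate
15 | (3E,7E,11R)-11-(TBSO)-4,8,12-trimethyltrideca-3,7,12-trien-1-ol | C=C(C)[C@H](O[Si](C)(C)C(C)(C)C)CC/C(C)=C/CC/C(C)=C/CCO | intermediate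
16 | {[(3R,6E,10E)-13-bromo-2,6,10-trimethyltrideca-1,6,10-trien-3-yl]oxy}(tert-butyl)dimethylsilane | C=C(C)[C@H](O[Si](C)(C)C(C)(C)C)CC/C(C)=C/CC/C(C)=C/CCBr | intermediate
17 | prop-2-yn-1-ol | C#CCO | starting material
18 | bromo[(3E,7E,11R)-11-(TBSO)-4,8,12-trimethyltrideca-3,7,12-trien-1-yl]magnesium | C=C(C)[C@H](O[Si](C)(C)C(C)(C)C)CC/C(C)=C/CC/C(C)=C/CC[Mg]Br | intermediate
19 | chloro(prop-2-yn-1-olato)magnesium | C#CCO[Mg]Cl | intermediate
20 | (Z)-alkenylmagnesium bromide of 21 as its chloromagnesium alkoxide (Mg in place of I, OMgCl in place of OH) | C=C(C)[C@H](O[Si](C)(C)C(C)(C)C)CC/C(C)=C/CC/C(C)=C/CC/C(=C/[Mg]Br)CO[Mg]Cl | intermediate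
21 | (2Z,5E,9E,13R)-13-(TBSO)-2-(iodomethylidene)-6,10,14-trimethylpentadeca-5,9,14-trien-1-ol | C=C(C)[C@H](O[Si](C)(C)C(C)(C)C)CC/C(C)=C/CC/C(C)=C/CC/C(=C/I)CO | intermediate
22 | tert-butyl{[(2Z,5E,9E,13R)-13-(TBSO)-2-(iodomethylidene)-6,10,14-trimethylpentadeca-5,9,14-trien-1-yl]oxy}dimethylsilane | C=C(C)[C@H](O[Si](C)(C)C(C)(C)C)CC/C(C)=C/CC/C(C)=C/CC/C(=C/I)CO[Si](C)(C)C(C)(C)C | intermediate
23 | D-malic acid, (R)-2-hydroxybutanedioic acid | OC(=O)C[C@@H](O)C(=O)O | starting material
24 | (R)-2-(2,2-dimethyl-5-oxo-1,3-dioxolan-4-yl)acetic acid | OC(=O)C[C@H]1OC(C)(C)OC1=O | intermediate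
25 | (R)-5-[(2Z,6E,10E,14R)-14-(TBSO)-3-(TBSO-methyl)-7,11,15-trimethylhexadeca-2,6,10,15-tetraen-1-yl]-2,2-dimethyl-1,3-dioxolan-4-one | C=C(C)[C@H](O[Si](C)(C)C(C)(C)C)CC/C(C)=C/CC/C(C)=C/CC/C(=C/C[C@H]1OC(C)(C)OC1=O)CO[Si](C)(C)C(C)(C)C | intermediate
26 | (tributylstannyl)methanol | CCCC[Sn](CCCC)(CCCC)CO | starting material
27 | tributyl[(1-ethoxyethoxy)methyl]stannane | CCCC[Sn](CCCC)(CCCC)COC(C)OCC | intermediate
28 | [(1-ethoxyethoxy)methyl]lithium | [Li]COC(C)OCC | intermediate
29 | lithium (5R)-4-[(1-ethoxyethoxy)methyl]-2,2-dimethyl-5-[(2Z,6E,10E,14R)-14-(TBSO)-3-(TBSO-methyl)-7,11,15-trimethylhexadeca-2,6,10,15-tetraen-1-yl]-1,3-dioxolan-4-olate | [Li+].C=C(C)[C@H](O[Si](C)(C)C(C)(C)C)CC/C(C)=C/CC/C(C)=C/CC/C(=C/C[C@H]1OC(C)(C)OC1([O-])COC(C)OCC)CO[Si](C)(C)C(C)(C)C | intermediate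
30 | (3R,5Z,9E,13E,17R)-17-(TBSO)-6-(TBSO-methyl)-1-(1-ethoxyethoxy)-3-hydroxy-10,14,18-trimethylnonadeca-5,9,13,18-tetraen-2-one | C=C(C)[C@H](O[Si](C)(C)C(C)(C)C)CC/C(C)=C/CC/C(C)=C/CC/C(=C/C[C@@H](O)C(=O)COC(C)OCC)CO[Si](C)(C)C(C)(C)C | intermediate
31 | (triphenylphosphoranylidene)acetate ester of the C3 hydroxyl of 30 | C=C(C)[C@H](O[Si](C)(C)C(C)(C)C)CC/C(C)=C/CC/C(C)=C/CC/C(=C/C[C@@H](OC(=O)C=P(c1ccccc1)(c1ccccc1)c1ccccc1)C(=O)COC(C)OCC)CO[Si](C)(C)C(C)(C)C | intermediate
32 | (R)-4-[(1-ethoxyethoxy)methyl]-5-[(2Z,6E,10E,14R)-14-(TBSO)-3-(TBSO-methyl)-7,11,15-trimethylhexadeca-2,6,10,15-tetraen-1-yl]furan-2(5H)-one | C=C(C)[C@H](O[Si](C)(C)C(C)(C)C)CC/C(C)=C/CC/C(C)=C/CC/C(=C/C[C@H]1OC(=O)C=C1COC(C)OCC)CO[Si](C)(C)C(C)(C)C | intermediate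
33 | hippolide H, (R)-5-[(2Z,6E,10E,14R)-14-hydroxy-3-(hydroxymethyl)-7,11,15-trimethylhexadeca-2,6,10,15-tetraen-1-yl]-4-(hydroxymethyl)furan-2(5H)-one | C=C(C)[C@H](O)CC/C(C)=C/CC/C(C)=C/CC/C(=C/C[C@H]1OC(=O)C=C1CO)CO | target

**Step count**

Total: 16 steps. Longest linear sequence: 14 steps (steps 1–10, 12, 14, 15, 16); steps 11 and 13 are side branches.

**Steps most likely to fail, with fallbacks**

The proposed photochemical coupling of step 12 is the least certain step. It has not been shown with alkenyl iodides; iodide may quench the iron cycle, and protodecarboxylation of 24 may compete. The fallback is known chemistry and sets out from 24 (with 22). Acid 24 is esterified with N-hydroxyphthalimide and N,N′-diisopropylcarbodiimide to 1,3-dioxoisoindolin-2-yl (R)-2-(2,2-dimethyl-5-oxo-1,3-dioxolan-4-yl)acetate F2. F2 is then coupled with 22 by the nickel-electrocatalytic decarboxylative alkenylation of step 6 (NiCl2·6H2O, 2,2′-bipyridine, AgNO3, Mg anode, DMF). The fallback comes back to the route at 25.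

The carbomagnesiation of step 9 uses the advanced Grignard reagent 18 as the limiting partner. The acidic alkyne C–H of the propargylic alkoxide can protonate part of it, and such additions normally need excess Grignard reagent. The fallback sets out from 16 (through 18). The Grignard reagent is added, with CuI, to 3-(trimethylsilyl)prop-2-yn-1-ol that has been deprotonated with i-PrMgCl; this alkynol has no acidic C–H. Iodine quench gives (2Z,5E,9E,13R)-13-(TBSO)-2-[iodo(trimethylsilyl)methylidene]-6,10,14-trimethylpentadeca-5,9,14-trien-1-ol F1. NaOMe in MeOH then removes the silyl group from the 1-iodo-1-silylalkene with retention. The fallback comes back to the route at 21.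

The organolithium addition of step 14 can fail by enolisation of the dioxolanone (which would erode C4) or by a second addition. The fallback sets out from 25. The dioxolanone is opened with Me2AlN(OMe)Me (from AlMe3 and MeNHOMe·HCl) to the Weinreb amide (2R,4Z,8E,12E,16R)-16-(TBSO)-5-(TBSO-methyl)-2-hydroxy-N-methoxy-N,9,13,17-tetramethyloctadeca-4,8,12,17-tetraenamide F3. Its α-alkoxide suppresses enolisation, and the chelated adduct with alkoxymethyllithium 28 (3 equiv, THF, −78 °C) cannot add twice. The fallback comes back to the route at 30.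

**Further compounds**

F1 | step 9 | (2Z,5E,9E,13R)-13-(TBSO)-2-[iodo(trimethylsilyl)methylidene]-6,10,14-trimethylpentadeca-5,9,14-trien-1-ol | C=C(C)[C@H](O[Si](C)(C)C(C)(C)C)CC/C(C)=C/CC/C(C)=C/CC/C(CO)=C(/I)[Si](C)(C)C
F2 | step 12 | 1,3-dioxoisoindolin-2-yl (R)-2-(2,2-dimethyl-5-oxo-1,3-dioxolan-4-yl)acetate | O=C(C[C@H]1OC(C)(C)OC1=O)ON1C(=O)c2ccccc2C1=O
F3 | step 14 | (2R,4Z,8E,12E,16R)-16-(TBSO)-5-(TBSO-methyl)-2-hydroxy-N-methoxy-N,9,13,17-tetramethyloctadeca-4,8,12,17-tetraenamide | C=C(C)[C@H](O[Si](C)(C)C(C)(C)C)CC/C(C)=C/CC/C(C)=C/CC/C(=C/C[C@@H](O)C(=O)N(C)OC)CO[Si](C)(C)C(C)(C)C
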